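**Retrosynthetic overview**
- The target is reached by global hydrogenolysis of its tribenzyl-protected form (two benzyl ethers on ring A, benzyl ester on ring B).
- Key disconnection: the depside ester is cut on both sides of its carbonyl carbon, which is carbon monoxide, inserted by palladium catalysis between a ring A aryl iodide and the free 4-OH of benzyl olivetolate. No ring A benzoic acid and no condensing agent is used.
- The ring A aryl iodide comes from regioselective iodination of a 1-arylpentan-3-one, itself made in one step by Heck arylation of pent-1-en-3-ol with an aryl bromide.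
- Benzyl olivetolate comes from olivetolic acid by selective carboxylate benzylation.
- No ring is formed: both benzene rings are bought, ring A in the aryl bromide and ring B in olivetolic acid.

Assumption: the target SMILES has no stereocentre and no stereogenic double bond, so the compound is achiral and the "single enantiomer" is the compound itself; 1,3-bis(benzyloxy)-5-bromobenzene and olivetolic acid are taken as catalogue compounds.

**Route**

Step 1
Reactants: 1 1,3-bis(benzyloxy)-5-bromobenzene; 2 pent-1-en-3-ol (racemic, 1.5 equiv)
Product: 4 1-[3,5-bis(benzyloxy)phenyl]pentan-3-one, via enol tautomer 3 (not isolated)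
Conditions: Pd(OAc)2 (2 mol%), PPh3 (4 mol%), NaHCO3 (1.5 equiv), DMF, 110 °C
Reagents that add atoms: none
Why: Heck arylation of an allylic alcohol, in which the arylpalladium bromide adds to the terminal alkene carbon and β-hydride elimination toward the carbinol carbon gives enol 3, which tautomerises to the saturated ketone, so the whole 3-oxopentyl chain is installed in one operation and the carbinol centre of racemic 2 becomes the carbonyl carbon (no stereocentre is formed).

Step 2
Reactants: 4 1-[3,5-bis(benzyloxy)phenyl]pentan-3-one
Product: 5 1-[3,5-bis(benzyloxy)-2-iodophenyl]pentan-3-one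
Conditions: NIS (1.05 equiv), TFA (10 mol%), MeCN, 0 °C to rt, dark
Reagents that add atoms: N-iodosuccinimide (NIS), O=C1CCC(=O)N1I
Why: Electrophilic aromatic iodination (SEAr) at the ring carbon next to the side chain, which is para to one benzyloxy group and ortho to the other and is attacked in preference to the more shielded carbon between the two benzyloxy groups, as is general for 3,5-dialkoxyalkylbenzenes, while one equivalent of NIS at low temperature holds the reaction at the mono-iodide (no stereocentre is formed).

Step 3
Reactants: 6 olivetolic acid (2,4-dihydroxy-6-pentylbenzoic acid)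
Product: 7 benzyl 2,4-dihydroxy-6-pentylbenzoate
Conditions: BnBr (1.05 equiv), KHCO3 (1.2 equiv), DMF, rt
Reagents that add atoms: benzyl bromide, BrCc1ccccc1
Why: Chemoselective carboxylate O-alkylation (SN2), because KHCO3 deprotonates only the carboxylic acid and not the phenols, so the benzyl ester forms and both hydroxyl groups stay free (no stereocentre is formed).

Step 4
Reactants: 5 1-[3,5-bis(benzyloxy)-2-iodophenyl]pentan-3-one; 7 benzyl 2,4-dihydroxy-6-pentylbenzoate (1.2 equiv)
Product: 8 benzyl 4-{[2,4-bis(benzyloxy)-6-(3-oxopentyl)benzoyl]oxy}-2-hydroxy-6-pentylbenzoate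
Conditions: CO (1 atm), Pd(OAc)2 (5 mol%), Xantphos (6 mol%), Et3N (2 equiv), toluene, 80 °C
Reagents that add atoms: carbon monoxide, [C-]#[O+]
Why: Palladium-catalysed carbonylative esterification (aryloxycarbonylation, a Heck-type carbonylation), in which the carbon–iodine bond of 5 adds oxidatively to zerovalent palladium formed in situ from Pd(OAc)2 and Xantphos, CO inserts to give the aroylpalladium iodide, and the phenoxide of the more acidic, unhindered 4-OH of 7 is acylated by acyl–oxygen reductive elimination, which the wide bite angle of Xantphos favours, while the 2-OH stays locked in its hydrogen bond to the ester carbonyl and Et3N is too weak to enolise the ketone (no stereocentre is formed).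

Step 5
Reactants: 8 benzyl 4-{[2,4-bis(benzyloxy)-6-(3-oxopentyl)benzoyl]oxy}-2-hydroxy-6-pentylbenzoate
Product: 9 4-{[2,4-dihydroxy-6-(3-oxopentyl)benzoyl]oxy}-2-hydroxy-6-pentylbenzoic acid (CNP0311703.0)
Conditions: H2 (1 atm), 10% Pd/C, EtOAc, rt
Reagents that add atoms: none
Why: Catalytic hydrogenolysis removes the two benzyl aryl ethers and the benzyl ester in one operation, while the aliphatic ketone, the diaryl ester and both arenes are inert to Pd/C at 1 atm and room temperature, and the achiral target has no stereocentre to control.

**Compound list**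
1 | 1,3-bis(benzyloxy)-5-bromobenzene | Brc1cc(OCc2ccccc2)cc(OCc2ccccc2)c1 | starting material
2 | pent-1-en-3-ol (racemic; its carbinol centre becomes the ketone carbon) | CCC(O)C=C | starting material
3 | (Z)-1-[3,5-bis(benzyloxy)phenyl]pent-2-en-3-ol (enol tautomer of 4, not isolated; drawn as Z, geometry is lost on tautomerisation) | CC/C(O)=C/Cc1cc(OCc2ccccc2)cc(OCc2ccccc2)c1 | intermediate
4 | 1-[3,5-bis(benzyloxy)phenyl]pentan-3-one | CCC(=O)CCc1cc(OCc2ccccc2)cc(OCc2ccccc2)c1 | intermediate
5 | 1-[3,5-bis(benzyloxy)-2-iodophenyl]pentan-3-one | CCC(=O)CCc1cc(OCc2ccccc2)cc(OCc2ccccc2)c1I | intermediate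
6 | olivetolic acid (2,4-dihydroxy-6-pentylbenzoic acid) | CCCCCc1cc(O)cc(O)c1C(=O)O | starting material
7 | benzyl 2,4-dihydroxy-6-pentylbenzoate | CCCCCc1cc(O)cc(O)c1C(=O)OCc1ccccc1 | intermediate
8 | benzyl 4-{[2,4-bis(benzyloxy)-6-(3-oxopentyl)benzoyl]oxy}-2-hydroxy-6-pentylbenzoate | CCCCCc1cc(OC(=O)c2c(OCc3ccccc3)cc(OCc3ccccc3)cc2CCC(=O)CC)cc(O)c1C(=O)OCc1ccccc1 | intermediate
9 | 4-{[2,4-dihydroxy-6-(3-oxopentyl)benzoyl]oxy}-2-hydroxy-6-pentylbenzoic acid (achiral) | CCCCCc1cc(OC(=O)c2c(O)cc(O)cc2CCC(=O)CC)cc(O)c1C(=O)O | target

**Step count**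
Total steps: 5.
Longest linear sequence: 4 steps (steps 1, 2, 4, 5, from 1 to 9); step 3 is a one-step side branch.

**Three steps most likely to fail**

Step 4 (carbonylative coupling) is the main risk. The aryl iodide is electron-rich and flanked by two ortho substituents, and the resorcylate phenoxide is a weak nucleophile. Acyl–oxygen reductive elimination may therefore lose to hydrodeiodination, or the aroylpalladium may be captured by the side-chain ketone enol. The fallback sets out from 5 and comes back at 8, and separates CO insertion from the hindered ester formation. Fluorocarbonylation of 5 (Pd(OAc)2, Xantphos, N-formylsaccharin as CO source, KF, DMF, 80 °C) gives 2,4-bis(benzyloxy)-6-(3-oxopentyl)benzoyl fluoride F1, a small and robust acyl donor. F1 then acylates the 4-OH of 7 by ordinary addition–elimination (K2CO3, MeCN, rt) to give 8.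

Step 2 (iodination) may give some di-iodide at the second, equivalent ring position, or minor α-iodination of the ketone. The fallback sets out from 4 and comes back at 8, and gives up the halide and CO altogether. Vilsmeier–Haack formylation of 4 (POCl3, DMF, 0 °C to rt, then aqueous NaOAc) stops cleanly at mono-substitution at the same ring carbon and gives 2,4-bis(benzyloxy)-6-(3-oxopentyl)benzaldehyde F2. Pinnick oxidation (NaClO2, NaH2PO4, 2-methylbut-2-ene, t-BuOH/H2O, rt) gives 2,4-bis(benzyloxy)-6-(3-oxopentyl)benzoic acid F3. Mixed-anhydride esterification of F3 with 7 (TFAA, toluene, rt) gives 8.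

Step 1 (Heck reaction) may suffer from sluggish oxidative addition of the aryl bromide. It may also give regioisomers: the branched α-aryl ketone, or the aryl allylic alcohol from β-hydride elimination away from the carbinol. The fallback sets out from 1 and comes back at 4, and replaces the Heck reaction by a conjugate addition. Miyaura borylation of 1 (B2pin2, KOAc, Pd(dppf)Cl2, dioxane, 90 °C) gives 2-[3,5-bis(benzyloxy)phenyl]-4,4,5,5-tetramethyl-1,3,2-dioxaborolane F4. Rhodium-catalysed 1,4-addition of F4 to pent-1-en-3-one ([Rh(cod)Cl]2 (1.5 mol%), KOH, dioxane/H2O, 50 °C) gives 4 with no regiochemical ambiguity.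

**Further compounds**
F1 | step 4 | 2,4-bis(benzyloxy)-6-(3-oxopentyl)benzoyl fluoride | CCC(=O)CCc1cc(OCc2ccccc2)cc(OCc2ccccc2)c1C(F)=O
F2 | step 2 | 2,4-bis(benzyloxy)-6-(3-oxopentyl)benzaldehyde | CCC(=O)CCc1cc(OCc2ccccc2)cc(OCc2ccccc2)c1C=O
F3 | step 2 | 2,4-bis(benzyloxy)-6-(3-oxopentyl)benzoic acid | CCC(=O)CCc1cc(OCc2ccccc2)cc(OCc2ccccc2)c1C(=O)O
F4 | step 1 | 2-[3,5-bis(benzyloxy)phenyl]-4,4,5,5-tetramethyl-1,3,2-dioxaborolane | CC1(C)OB(OC1(C)C)c1cc(OCc2ccccc2)cc(OCc2ccccc2)c1
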